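**Assumptions.** Ring positions use eremophilane numbering (C1–C10; angular methyl on C5; carboxyl carbon C15 on C4; acrolein unit C11–C13 on C7), and β means the face of the angular methyl. Numbers are given to starting materials whose carbons reach the target, to all intermediates and to the target; other reagents appear with SMILES in each step. The route is a paper plan built on literature precedent and analogy; nothing here has been run.

## Retrosynthetic overview

1. Integric acid ⇒ α-methylenation of the C12 aldehyde 25, which comes from oxidative cleavage of a C7 allyl group.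
2. The C1 ester ⇒ axial 1β-alcohol 15 + (2E,4S)-2,4-dimethyloct-2-enoic acid 22. The acid comes from (S)-2-methylhexanal, made by ene-reductase reduction of (E)-2-methylhex-2-enal.
3. 15 ⇒ γ-hydroxylation of the silyl dienol ether of 7α-allyl octalone 13 ⇒ α′-allylation of enone ester 11.
4. 11 ⇒ (S)-Wieland–Miescher ketone 4: the C4 carboxyl comes from methylenation, hydroboration anti to the angular methyl, and oxidation, with the enone masked as a dithiolane.
5. Ring order: ring B is the preformed cyclohexanedione; ring A is closed by the L-proline-catalysed aldol condensation, which sets C5 first.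

## Core

**Step 1**
Reactants: 1 (2-methylcyclohexane-1,3-dione), 2 (methyl vinyl ketone)
Product: 3 (2-methyl-2-(3-oxobutyl)cyclohexane-1,3-dione)
Conditions: H2O, AcOH (cat.), hydroquinone (cat.), 75 °C
Reagents that add atoms: none (all atoms from 1 and 2)
Why: Michael addition of the dione enol to the enone at the only nucleophilic carbon gives the achiral triketone.

**Step 2**
Reactants: 3
Product: 4 ((S)-Wieland–Miescher ketone)
Conditions: L-proline (5 mol%), DMSO, rt, 5 d; recrystallise (Et2O) to ≥99% ee
Reagents that add atoms: none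
Why: Hajos–Parrish–Eder–Sauer–Wiechert aldol condensation, in which the proline enamine of the side-chain ketone attacks one of the two enantiotopic ring carbonyls and sets the quaternary centre (S in 4, C5 of the target).

**Step 3**
Reactants: 4
Product: 5 (4 with the enone carbonyl as a 1,3-dithiolane; saturated ketone free)
Conditions: HSCH2CH2SH, p-TsOH (cat.), AcOH, rt
Reagents that add atoms: ethane-1,2-dithiol, SCCS
Why: Chemoselective dithioketalisation of the conjugated carbonyl, while the neopentyl C4 ketone is left alone, masks the enone against the ylide and borane.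

**Step 4**
Reactants: 5, 6 (methyltriphenylphosphonium bromide)
Product: 7 (C4 exocyclic methylene dithiolane)
Conditions: KOt-Bu, PhMe, 90 °C
Reagents that add atoms: none beyond 6
Why: Wittig methylenation with the small unstabilised ylide works on the hindered ketone and installs C15.

**Step 5**
Reactants: 7
Product: 8 (primary alcohol, CH2OH on C4 β, cis to the angular methyl; dithiolane retained)
Conditions: 9-BBN, THF, 65 °C; then NaOH, H2O2, 0 °C → rt
Reagents that add atoms: hydrogen peroxide, OO
Why: Hydroboration–oxidation with 9-BBN, which ignores the trisubstituted ring alkene and adds to the α face anti to the axial angular methyl, puts H on C4 from α and leaves the anti-Markovnikov CH2OH β, setting C4 irreversibly.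

**Step 6**
Reactants: 8
Product: 9 ((4aR,5S)-5-(hydroxymethyl)-4a-methyl-4,4a,5,6,7,8-hexahydronaphthalen-2(3H)-one)
Conditions: PhI(OCOCF3)2, MeCN/H2O (9:1), 0 °C → rt
Reagents that add atoms: water, O
Why: Oxidative dethioketalisation (Stork–Zhao) by S-activation and hydrolysis restores the enone without affecting the primary alcohol or C4.

**Step 7**
Reactants: 9
Product: 10 ((1S,8aR)-8a-methyl-6-oxo-1,2,3,4,6,7,8,8a-octahydronaphthalene-1-carboxylic acid)
Conditions: TEMPO (cat.), PhI(OAc)2, MeCN/H2O (1:1), rt
Reagents that add atoms: water, O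
Why: Oxoammonium (TEMPO) oxidation takes the primary alcohol through the aldehyde hydrate to the acid under near-neutral conditions that leave the enone intact and do not epimerise C4.

**Step 8**
Reactants: 10
Product: 11 (4-methoxybenzyl ester of 10)
Conditions: PMBCl, Cs2CO3, DMF, rt
Reagents that add atoms: 4-methoxybenzyl chloride, COc1ccc(CCl)cc1
Why: SN2 O-alkylation of the carboxylate is insensitive to the hindered acyl carbon and gives an ester that survives base, silyl triflate and peracid but is cleaved by TFA.

**Step 9**
Reactants: 11, 12 (allyl bromide)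
Product: 13 (4-methoxybenzyl (1S,7R,8aR)-7-allyl-8a-methyl-6-oxo-1,2,3,4,6,7,8,8a-octahydronaphthalene-1-carboxylate; allyl α, trans to the angular methyl)
Conditions: LDA (1.05 equiv), THF, −78 °C; 12, DMPU, −78 → −30 °C; then DBU (cat.), PhMe, rt
Reagents that add atoms: none beyond 12
Why: Kinetic α′-deprotonation gives the cross-conjugated dienolate (the hindered ester α-H is untouched), which is allylated at C7, and DBU equilibrates this epimerisable centre to the equatorial 7α isomer that avoids a 1,3-diaxial clash with the angular methyl.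

**Step 10**
Reactants: 13
Product: 14 (8-(tert-butyldimethylsilyloxy)-1(10),8-diene; extended silyl dienol ether)
Conditions: TBSOTf, Et3N, CH2Cl2, 0 °C
Reagents that add atoms: TBSOTf, CC(C)(C)[Si](C)(C)OS(=O)(=O)C(F)(F)F
Why: Soft enolisation gives the thermodynamic heteroannular dienol ether because the α′ position is now tertiary and γ-deprotonation of the silyloxocarbenium ion at C1 is favoured.

**Step 11**
Reactants: 14
Product: 15 (4-methoxybenzyl (1S,4R,7R,8aR)-7-allyl-4-hydroxy-8a-methyl-6-oxo-1,2,3,4,6,7,8,8a-octahydronaphthalene-1-carboxylate; axial 1β-OH)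
Conditions: mCPBA (1.05 equiv), NaHCO3, CH2Cl2, −20 °C; then HF·pyridine, THF, 0 °C
Reagents that add atoms: mCPBA, O=C(OO)c1cccc(Cl)c1
Why: Vinylogous Rubottom oxidation, in which the peracid attacks the electron-rich γ,δ-alkene axially on the β face so that ring B goes straight to a chair, gives the axial 1β-alcohol syn to the angular methyl, as in 6β-hydroxylation of steroidal 3,5-dienol ethers.

## Side chain

**Step 12**
Reactants: 16 (butanal), 17 (2-(triphenylphosphoranylidene)propanal)
Product: 18 ((E)-2-methylhex-2-enal)
Conditions: PhMe, 90 °C; distil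
Reagents that add atoms: none beyond 16 and 17
Why: Wittig olefination with the formyl-stabilised ylide gives the (E)-trisubstituted enal.

**Step 13**
Reactants: 18
Product: 19 ((S)-2-methylhexanal)
Conditions: ene-reductase (Old Yellow Enzyme family, (S)-selective OYE2/OYE3 type), NADP+ (cat.), glucose, glucose dehydrogenase, KPi pH 7.0/MTBE (4:1), 30 °C; MTBE phase dried and used directly
Reagents that add atoms: none (H only)
Why: Asymmetric bioreduction by the flavin-dependent ene-reductase adds hydride to Cβ and a tyrosine proton to Cα on the opposite face, giving the (S)-α-methyl aldehyde from the (E)-enal, while the MTBE phase and short contact time limit racemisation.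

**Step 14**
Reactants: 19, 20 (ethyl 2-(triphenylphosphoranylidene)propanoate)
Product: 21 (ethyl (2E,4S)-2,4-dimethyloct-2-enoate)
Conditions: MTBE/CH2Cl2, rt → 40 °C
Reagents that add atoms: none beyond 20
Why: Wittig reaction with the stabilised α-methyl ylide is E-selective and runs under neutral conditions that do not racemise the α-branched aldehyde.

**Step 15**
Reactants: 21
Product: 22 ((2E,4S)-2,4-dimethyloct-2-enoic acid)
Conditions: LiOH, THF/MeOH/H2O, 40 °C; then aq. citric acid
Reagents that add atoms: lithium hydroxide, [Li+].[OH-]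
Why: Saponification leaves the γ-stereocentre and the E-alkene untouched because the γ-H of an enoate is not acidic to hydroxide.

## Coupling and endgame

**Step 16**
Reactants: 15, 22
Product: 23 (PMB ester carrying the 1β-(2E,4S)-2,4-dimethyloct-2-enoyloxy group; 1S,4R,7R,8aR)
Conditions: 22, 2,4,6-trichlorobenzoyl chloride, Et3N, PhMe, rt; then 15, DMAP, PhMe, 40 °C
Reagents that add atoms: none (all atoms from 15 and 22)
Why: Yamaguchi esterification through the mixed anhydride and acyl-pyridinium acylates the hindered axial alcohol with retention at C1, and the α-methyl group of the acid disfavours γ-deprotonation (A1,3 strain).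

**Step 17**
Reactants: 23
Product: 24 ((1S,4R,7R,8aR)-7-allyl-4-{[(2E,4S)-2,4-dimethyloct-2-enoyl]oxy}-8a-methyl-6-oxo-1,2,3,4,6,7,8,8a-octahydronaphthalene-1-carboxylic acid)
Conditions: TFA, anisole, CH2Cl2, 0 °C
Reagents that add atoms: none
Why: Acidolysis of the PMB ester via the anisole-trapped benzylic cation frees the acid before any acid-sensitive 1,4-keto-aldehyde exists, and the γ-acyloxy enone does not ionise.

**Step 18**
Reactants: 24
Product: 25 ((1S,4R,7S,8aR)-4-{[(2E,4S)-2,4-dimethyloct-2-enoyl]oxy}-8a-methyl-6-oxo-7-(2-oxoethyl)-1,2,3,4,6,7,8,8a-octahydronaphthalene-1-carboxylic acid)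
Conditions: OsO4 (2 mol%), NaIO4, 2,6-lutidine, dioxane/H2O (3:1), rt
Reagents that add atoms: osmium tetroxide, O=[Os](=O)(=O)=O (reoxidised by NaIO4, [Na+].[O-]I(=O)(=O)=O)
Why: Lemieux–Johnson cleavage is selective for the electron-rich terminal alkene over the conjugated, trisubstituted enone and enoate.

**Step 19**
Reactants: 25, 26 (N,N-dimethylmethyleneiminium iodide, Eschenmoser's salt)
Product: 27 (integric acid)
Conditions: 26, Et3N, CH2Cl2, rt; pH 4 buffer work-up
Reagents that add atoms: none beyond 26
Why: Eschenmoser α-methylenation (Mannich reaction at the aldehyde α-CH2, then elimination of Me2NH) gives the 2-substituted acrolein, and C7 stays in its thermodynamically preferred 7α configuration.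

## Compound list

1 | 2-methylcyclohexane-1,3-dione | CC1C(=O)CCCC1=O | starting material
2 | methyl vinyl ketone | CC(=O)C=C | starting material
3 | 2-methyl-2-(3-oxobutyl)cyclohexane-1,3-dione | CC(=O)CCC1(C)C(=O)CCCC1=O | intermediate
4 | (S)-8a-methyl-3,4,8,8a-tetrahydronaphthalene-1,6(2H,7H)-dione | C[C@]12CCC(=O)C=C1CCCC2=O | intermediate
5 | (S)-enone 1,3-dithiolane of 4 | C[C@]12CCC3(SCCS3)C=C1CCCC2=O | intermediate
6 | methyltriphenylphosphonium bromide | C[P+](c1ccccc1)(c1ccccc1)c1ccccc1.[Br-] | starting material
7 | (R)-C4-methylene dithiolane | C[C@]12CCC3(SCCS3)C=C1CCCC2=C | intermediate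
8 | C4β-hydroxymethyl dithiolane (4S,5R, eremophilane numbering) | C[C@]12CCC3(SCCS3)C=C1CCC[C@@H]2CO | intermediate
9 | (4aR,5S)-5-(hydroxymethyl)-4a-methyl-4,4a,5,6,7,8-hexahydronaphthalen-2(3H)-one | C[C@]12CCC(=O)C=C1CCC[C@@H]2CO | intermediate
10 | (1S,8aR)-8a-methyl-6-oxo-1,2,3,4,6,7,8,8a-octahydronaphthalene-1-carboxylic acid | C[C@]12CCC(=O)C=C1CCC[C@@H]2C(=O)O | intermediate
11 | 4-methoxybenzyl ester of 10 | C[C@]12CCC(=O)C=C1CCC[C@@H]2C(=O)OCc1ccc(OC)cc1 | intermediate
12 | allyl bromide | C=CCBr | starting material
13 | PMB (1S,7R,8aR)-7-allyl-8a-methyl-6-oxo-octahydronaphthalene-1-carboxylate | C=CC[C@@H]1C[C@@]2(C)C(=CC1=O)CCC[C@@H]2C(=O)OCc1ccc(OC)cc1 | intermediate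
14 | PMB (1S,7R,8aR)-7-allyl-6-(TBSO)-8a-methyl-1,2,3,7,8,8a-hexahydronaphthalene-1-carboxylate | C=CC[C@@H]1C[C@@]2(C)C(C=C1O[Si](C)(C)C(C)(C)C)=CCC[C@@H]2C(=O)OCc1ccc(OC)cc1 | intermediate
15 | PMB (1S,4R,7R,8aR)-7-allyl-4-hydroxy-8a-methyl-6-oxo-octahydronaphthalene-1-carboxylate | C=CC[C@@H]1C[C@@]2(C)C(=CC1=O)[C@H](O)CC[C@@H]2C(=O)OCc1ccc(OC)cc1 | intermediate
16 | butanal | CCCC=O | starting material
17 | 2-(triphenylphosphoranylidene)propanal | CC(C=O)=P(c1ccccc1)(c1ccccc1)c1ccccc1 | starting material
18 | (E)-2-methylhex-2-enal | CCC/C=C(\C)C=O | intermediate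
19 | (S)-2-methylhexanal | O=C[C@@H](C)CCCC | intermediate
20 | ethyl 2-(triphenylphosphoranylidene)propanoate | CCOC(=O)C(C)=P(c1ccccc1)(c1ccccc1)c1ccccc1 | starting material
21 | ethyl (2E,4S)-2,4-dimethyloct-2-enoate | CCOC(=O)/C(C)=C/[C@@H](C)CCCC | intermediate
22 | (2E,4S)-2,4-dimethyloct-2-enoic acid | OC(=O)/C(C)=C/[C@@H](C)CCCC | intermediate
23 | PMB (1S,4R,7R,8aR)-7-allyl-4-[(2E,4S)-2,4-dimethyloct-2-enoyloxy]-8a-methyl-6-oxo-octahydronaphthalene-1-carboxylate | C=CC[C@@H]1C[C@@]2(C)C(=CC1=O)[C@H](OC(=O)/C(C)=C/[C@@H](C)CCCC)CC[C@@H]2C(=O)OCc1ccc(OC)cc1 | intermediate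
24 | free acid of 23 | C=CC[C@@H]1C[C@@]2(C)C(=CC1=O)[C@H](OC(=O)/C(C)=C/[C@@H](C)CCCC)CC[C@@H]2C(=O)O | intermediate
25 | (1S,4R,7S,8aR)-7-(2-oxoethyl) acid | O=CC[C@@H]1C[C@@]2(C)C(=CC1=O)[C@H](OC(=O)/C(C)=C/[C@@H](C)CCCC)CC[C@@H]2C(=O)O | intermediate
26 | N,N-dimethylmethyleneiminium iodide | C=[N+](C)C.[I-] | starting material
27 | integric acid, (1S,4R,7S,8aR)-4-[(2E,4S)-2,4-dimethyloct-2-enoyloxy]-8a-methyl-6-oxo-7-(3-oxoprop-1-en-2-yl)-1,2,3,4,6,7,8,8a-octahydronaphthalene-1-carboxylic acid | C=C(C=O)[C@@H]1C[C@@]2(C)C(=CC1=O)[C@H](OC(=O)/C(C)=C/[C@@H](C)CCCC)CC[C@@H]2C(=O)O | target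

## Summary

Total steps: 19 (core 11, side chain 4, coupling and endgame 4).
Longest linear sequence: 15 steps (Steps 1–11, then 16–19).

Steps most likely to fail:

1. **Step 11 (γ-hydroxylation).** The 1β:1α ratio may be poor in this bicyclic system, which is less rigid than a steroid. Fallback: separate the equatorial 1α-alcohol and couple it with 22 under Mitsunobu conditions (PPh3, DIAD), which inverts C1 and gives 23 directly.
2. **Step 13 (ene-reductase).** Enantioselectivity may be incomplete, or aldehyde 19 may racemise in buffer. Fallback: use the same enzyme class on methyl 2-(hydroxymethyl)acrylate to make the configurationally stable Roche ester, then build (S)-2-methylhexanol by O-silylation, ester reduction, tosylation, n-propyl cuprate displacement and desilylation, and oxidise just before Step 14.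
3. **Step 19 (late α-methylenation).** Base may move the exocyclic alkene into conjugation with the C8 ketone. Fallback: introduce C11–C13 earlier as a protected allylic alcohol by Pd-catalysed α-alkenylation of the C7 enolate of 11 with 2-bromoallyl TBS ether, and finish with desilylation and MnO2 oxidation to the enal.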